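**Plan**
Side-chain labels: C1' is the sp2 carbon on C2, C2' is =CH2, C3' is CH2OAc. The retrosynthesis cuts the C3–O angelate and C3'–O acetate bonds first. It then cuts C1'–C3' (traced back to a C1'–B bond), then C2–C3 and C1'–B in one operation, and last the C3a–CHO and O1–propargyl bonds of a purchased bromoresacetophenone.
Enabling feature: C3 (benzylic carbinol carbon on C3a) and C2 (bearing O1 and the 1,1-disubstituted C1'=C2' unit) form a homoallylic alcohol inside the dihydrofuran ring. This is the imprint of a γ-aryloxyallyl metal adding to an ortho aldehyde.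
Forward order: the benzene ring is bought. O-propargylation, silylation, ketalisation, isomerisation to the aryloxyallene and formylation give the open precursor. The dihydrofuran is the only ring made, and it closes in the copper-catalysed borylative cyclisation.
After ring closure, C1'–Bpin becomes C1'–CH2OH by one-carbon insertion and oxidation. Acetylation, unmasking of the ketone and C3–OH, angeloylation and desilylation follow.
Stereochemistry: C2 and C3 are both set in the cyclisation. The cis relation comes from a Z-allylcopper in a closed transition state, and the absolute sense comes from the chiral bisphosphine. The Z-alkene of the angelate is bought with angelic acid and preserved.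

Key step: step 6

Assumption: the enantiomer of Ph-BPE is chosen so that it leads to (2R,3R)-12. Precursor 9 is achiral, so either hand of the ligand would be used in the same way, and the first run shows which is needed.

Step 1
Reactants: 1 1-(5-bromo-2,4-dihydroxyphenyl)ethan-1-one; 2 propargyl bromide
Product: 3 1-[5-bromo-2-hydroxy-4-(prop-2-yn-1-yloxy)phenyl]ethan-1-one
Conditions: K2CO3 (1.1 equiv), acetone, reflux
Reagents that add atoms: none
Why: Williamson ether synthesis in which the C2 hydroxyl stays locked in its hydrogen bond to the acetyl oxygen, so that K2CO3 ionises only the more acidic C4 hydroxyl (para to the acetyl group and ortho to bromine) and alkylation should stop at the mono-ether.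

Step 2
Reactants: 3 1-[5-bromo-2-hydroxy-4-(prop-2-yn-1-yloxy)phenyl]ethan-1-one
Product: 4 1-[5-bromo-4-(prop-2-yn-1-yloxy)-2-(triisopropylsilyloxy)phenyl]ethan-1-one
Conditions: TIPSOTf, 2,6-lutidine, CH2Cl2, 0 °C to rt
Reagents that add atoms: triisopropylsilyl triflate, CC(C)[Si](C(C)C)(C(C)C)OS(=O)(=O)C(F)(F)F
Why: Silyl triflate silylation of a chelated phenol, fast enough at 0 °C with a hindered pyridine base to outrun enol silane formation at the methyl ketone, and TIPS is chosen because it is the common aryl silyl ether that best resists the alkoxide, organolithium and perborate reagents still to come while leaving with buffered fluoride at the end.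

Step 3
Reactants: 4 1-[5-bromo-4-(prop-2-yn-1-yloxy)-2-(triisopropylsilyloxy)phenyl]ethan-1-one
Product: 5 2-[5-bromo-4-(prop-2-yn-1-yloxy)-2-(triisopropylsilyloxy)phenyl]-2-methyl-1,3-dioxolane
Conditions: TMSOCH2CH2OTMS, TMSOTf (5 mol%), CH2Cl2, −78 to 0 °C; Et3N quench
Reagents that add atoms: 1,2-bis(trimethylsilyloxy)ethane, C[Si](C)(C)OCCO[Si](C)(C)C
Why: Noyori ketalisation, an aprotic acetal exchange driven by formation of hexamethyldisiloxane that copes with hindered, electron-rich aryl ketones, and it is placed before any aldehyde exists so that no discrimination between two carbonyl groups is needed.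

Step 4
Reactants: 5 2-[5-bromo-4-(prop-2-yn-1-yloxy)-2-(triisopropylsilyloxy)phenyl]-2-methyl-1,3-dioxolane
Product: 6 2-[5-bromo-4-(propa-1,2-dien-1-yloxy)-2-(triisopropylsilyloxy)phenyl]-2-methyl-1,3-dioxolane
Conditions: KOtBu (0.3 equiv), THF, 0 °C to rt
Reagents that add atoms: none
Why: Base-catalysed prototropic propargyl-to-allenyl isomerisation, the standard access to aryloxyallenes, run at a stage where the molecule holds no carbonyl group that the transient propargylic carbanion or the alkoxide could attack.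

Step 5
Reactants: 6 2-[5-bromo-4-(propa-1,2-dien-1-yloxy)-2-(triisopropylsilyloxy)phenyl]-2-methyl-1,3-dioxolane
Product: 9 5-(2-methyl-1,3-dioxolan-2-yl)-2-(propa-1,2-dien-1-yloxy)-4-(triisopropylsilyloxy)benzaldehyde, via aryllithium 7 (not isolated), via lithium hemiaminal alkoxide 8 (not isolated)
Conditions: n-BuLi (1.05 equiv), THF, −78 °C, 10 min; DMF, −78 to 0 °C; pH 7 phosphate buffer
Reagents that add atoms: N,N-dimethylformamide, CN(C)C=O
Why: Bromine–lithium exchange followed by Bouveault-type formylation with DMF: exchange at an ortho-alkoxy aryl bromide is complete within minutes at −78 °C, faster than deprotonation of the allenyl α-C–H, and adduct 8 holds the aldehyde masked until a neutral quench that spares the ketal and the allenyl ether.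

Step 6
Reactants: 9 5-(2-methyl-1,3-dioxolan-2-yl)-2-(propa-1,2-dien-1-yloxy)-4-(triisopropylsilyloxy)benzaldehyde; 10 bis(pinacolato)diboron
Product: 12 (2R,3R)-5-(2-methyl-1,3-dioxolan-2-yl)-2-[1-(pinacolboryl)ethenyl]-6-(triisopropylsilyloxy)-2,3-dihydro-1-benzofuran-3-ol (2,3-cis), via O-pinacolboryl ether 11 (not isolated)
Conditions: CuCl (5 mol%), Ph-BPE (6 mol%, enantiomer that gives the (2R,3R)-alcohol), NaOtBu (10 mol%), THF, 0 °C to rt, no proton source; pH 7 buffer work-up
Reagents that add atoms: none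
Why: LCu–OtBu and 10 give LCu–Bpin, which adds in a syn fashion to the unsubstituted C=C of the allenyl ether from the side remote from the aryloxy group, so that boron becomes bonded to the central carbon (the C1'–B bond) and copper to the CH2 terminus of a Z-configured allylcopper. The oxygen-bearing γ-carbon of this species then attacks the neighbouring formyl carbon through a closed six-membered array held together by a Cu–O contact, a 5-exo-trig closure on C=O that forms C2–C3 and the dihydrofuran ring, after which the copper alkoxide exchanges with 10 to release 11 and regenerate LCu–Bpin. The closest known reaction types are the enantioselective copper-catalysed three-component coupling of monosubstituted allenes, B2pin2 and aldehydes, and the borylative cyclisations of allenes tethered to carbonyl groups. The relative configuration follows from the Z geometry, because the O1–C7a–C3a tether must bridge the pseudo-axial γ-oxygen of the allyl unit and the pseudo-equatorial aryl group of the aldehyde, which forces the C3–O and C2–C1' bonds of the cyclic array onto the same face of the new ring (2,3-cis). The absolute configuration at both centres is fixed together by the C2-symmetric bisphosphine on copper, which decides which aldehyde face meets the allyl terminus. The step also needs chemoselectivity (borylcupration of the allene before the aldehyde, and the aldehyde as the only electrophile), which rests on the higher reactivity of allenes toward Cu–B, on the ortho placement that puts only the formyl group within reach, on the ketal that hides the C5 acetyl group, and on the absence of any proton source.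

Step 7
Reactants: 12 (2R,3R)-5-(2-methyl-1,3-dioxolan-2-yl)-2-[1-(pinacolboryl)ethenyl]-6-(triisopropylsilyloxy)-2,3-dihydro-1-benzofuran-3-ol
Product: 13 (2R,3R)-5-(2-methyl-1,3-dioxolan-2-yl)-2-[1-(pinacolboryl)ethenyl]-3-(triethylsilyloxy)-6-(triisopropylsilyloxy)-2,3-dihydro-1-benzofuran
Conditions: TESCl, imidazole, CH2Cl2, 0 °C to rt
Reagents that add atoms: chlorotriethylsilane, CC[Si](Cl)(CC)CC
Why: Routine chlorosilane/imidazole silylation that touches neither stereocentre and keeps the C3 oxygen from forming an internal borate with the cis boryl group or from quenching the carbenoid in step 8.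

Step 8
Reactants: 13 (2R,3R)-5-(2-methyl-1,3-dioxolan-2-yl)-2-[1-(pinacolboryl)ethenyl]-3-(triethylsilyloxy)-6-(triisopropylsilyloxy)-2,3-dihydro-1-benzofuran
Product: 16 2-[(2R,3R)-5-(2-methyl-1,3-dioxolan-2-yl)-3-(triethylsilyloxy)-6-(triisopropylsilyloxy)-2,3-dihydro-1-benzofuran-2-yl]prop-2-en-1-ol, via lithium chloromethylborate 14 (not isolated), via allylboronate 15 (not isolated)
Conditions: BrCH2Cl, n-BuLi, THF, −78 °C to rt; then NaBO3·4H2O, THF/H2O, rt
Reagents that add atoms: bromochloromethane, ClCBr; NaBO3·4H2O (sodium perborate tetrahydrate), [Na+].[O-]OB=O.O.O.O.O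
Why: Matteson homologation, in which LiCH2Cl made in the presence of 13 adds to boron and the alkenyl group of borate 14 migrates to carbon with loss of chloride to give allylboronate 15, followed by perborate oxidation of the C–B bond without allylic transposition, under conditions that leave C2 and C3 untouched and are mild enough for both silyl ethers and the ketal.

Step 9
Reactants: 16 2-[(2R,3R)-5-(2-methyl-1,3-dioxolan-2-yl)-3-(triethylsilyloxy)-6-(triisopropylsilyloxy)-2,3-dihydro-1-benzofuran-2-yl]prop-2-en-1-ol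
Product: 17 2-[(2R,3R)-5-(2-methyl-1,3-dioxolan-2-yl)-3-(triethylsilyloxy)-6-(triisopropylsilyloxy)-2,3-dihydro-1-benzofuran-2-yl]prop-2-en-1-yl acetate
Conditions: Ac2O, pyridine, DMAP (cat.), CH2Cl2, 0 °C
Reagents that add atoms: acetic anhydride, CC(=O)OC(C)=O
Why: DMAP-catalysed acetylation of the only free hydroxyl group under basic conditions that leave the acid-labile ketal and the silyl ethers alone.

Step 10
Reactants: 17 2-[(2R,3R)-5-(2-methyl-1,3-dioxolan-2-yl)-3-(triethylsilyloxy)-6-(triisopropylsilyloxy)-2,3-dihydro-1-benzofuran-2-yl]prop-2-en-1-yl acetate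
Product: 19 2-[(2R,3R)-5-acetyl-3-hydroxy-6-(triisopropylsilyloxy)-2,3-dihydro-1-benzofuran-2-yl]prop-2-en-1-yl acetate, via keto triethylsilyl ether 18 (not isolated)
Conditions: AcOH/THF/H2O 3:1:1, rt
Reagents that add atoms: water, O
Why: Acid-catalysed hydrolysis in which the electron-rich aryl ketal opens first through a stabilised oxocarbenium ion, the liberated acetyl group then lowers the donor power of O1 and of the C6 oxygen and so protects the benzylic C3–O bond from ionisation and dehydration to the benzofuran while the TES ether is solvolysed, and the aryl TIPS ether and allylic acetate are inert to aqueous acetic acid.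

Step 11
Reactants: 19 2-[(2R,3R)-5-acetyl-3-hydroxy-6-(triisopropylsilyloxy)-2,3-dihydro-1-benzofuran-2-yl]prop-2-en-1-yl acetate; 20 angelic acid [(Z)-2-methylbut-2-enoic acid]
Product: 22 (2R,3R)-5-acetyl-2-(3-acetoxyprop-1-en-2-yl)-6-(triisopropylsilyloxy)-2,3-dihydro-1-benzofuran-3-yl (Z)-2-methylbut-2-enoate, via angelic 2,4,6-trichlorobenzoic anhydride 21 (not isolated)
Conditions: 20, 2,4,6-trichlorobenzoyl chloride, Et3N, toluene, rt; then 19, 75 °C
Reagents that add atoms: none
Why: Yamaguchi-type mixed anhydride esterification run without a nucleophilic catalyst, the conditions established for passing on the angeloyl group without Z-to-E isomerisation, and since only the O–H bond of 19 is broken the C3 configuration is retained.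

Step 12
Reactants: 22 (2R,3R)-5-acetyl-2-(3-acetoxyprop-1-en-2-yl)-6-(triisopropylsilyloxy)-2,3-dihydro-1-benzofuran-3-yl (Z)-2-methylbut-2-enoate
Product: 23 (2R,3R)-5-acetyl-2-(3-acetoxyprop-1-en-2-yl)-6-hydroxy-2,3-dihydro-1-benzofuran-3-yl (Z)-2-methylbut-2-enoate (CNP0323250.1)
Conditions: TBAF, AcOH (1:1), THF, 0 °C
Reagents that add atoms: none
Why: Fluoride-mediated desilylation of an aryl silyl ether activated by the ortho acetyl group, buffered with acetic acid so that the product appears as the chelated phenol and not as the phenoxide, which avoids expulsion of the para-benzylic angelate (quinone methide formation), ester cleavage and isomerisation of the angelate.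

**Compound list**
1 | 1-(5-bromo-2,4-dihydroxyphenyl)ethan-1-one | CC(=O)c1cc(Br)c(O)cc1O | starting material
2 | propargyl bromide (3-bromoprop-1-yne) | C#CCBr | starting material
3 | 1-[5-bromo-2-hydroxy-4-(prop-2-yn-1-yloxy)phenyl]ethan-1-one | C#CCOc1cc(O)c(C(C)=O)cc1Br | intermediate
4 | 1-[5-bromo-4-(prop-2-yn-1-yloxy)-2-(triisopropylsilyloxy)phenyl]ethan-1-one | C#CCOc1cc(O[Si](C(C)C)(C(C)C)C(C)C)c(C(C)=O)cc1Br | intermediate
5 | 2-[5-bromo-4-(prop-2-yn-1-yloxy)-2-(triisopropylsilyloxy)phenyl]-2-methyl-1,3-dioxolane | C#CCOc1cc(O[Si](C(C)C)(C(C)C)C(C)C)c(C2(C)OCCO2)cc1Br | intermediate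
6 | 2-[5-bromo-4-(propa-1,2-dien-1-yloxy)-2-(triisopropylsilyloxy)phenyl]-2-methyl-1,3-dioxolane | C=C=COc1cc(O[Si](C(C)C)(C(C)C)C(C)C)c(C2(C)OCCO2)cc1Br | intermediate
7 | aryllithium derived from 6 (Li in place of Br) | [Li]c1cc(C2(C)OCCO2)c(O[Si](C(C)C)(C(C)C)C(C)C)cc1OC=C=C | intermediate
8 | lithium hemiaminal alkoxide, the DMF adduct of 7 (configuration at the new carbon irrelevant) | CN(C)C([O-])c1cc(C2(C)OCCO2)c(O[Si](C(C)C)(C(C)C)C(C)C)cc1OC=C=C.[Li+] | intermediate
9 | 5-(2-methyl-1,3-dioxolan-2-yl)-2-(propa-1,2-dien-1-yloxy)-4-(triisopropylsilyloxy)benzaldehyde | C=C=COc1cc(O[Si](C(C)C)(C(C)C)C(C)C)c(C2(C)OCCO2)cc1C=O | intermediate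
10 | bis(pinacolato)diboron | CC1(C)OB(OC1(C)C)B1OC(C)(C)C(C)(C)O1 | starting material
11 | O-pinacolboryl ether of 12 (2R,3R, cis) | C=C(B1OC(C)(C)C(C)(C)O1)[C@H]1Oc2cc(O[Si](C(C)C)(C(C)C)C(C)C)c(C3(C)OCCO3)cc2[C@H]1OB1OC(C)(C)C(C)(C)O1 | intermediate
12 | (2R,3R)-5-(2-methyl-1,3-dioxolan-2-yl)-2-[1-(pinacolboryl)ethenyl]-6-(triisopropylsilyloxy)-2,3-dihydro-1-benzofuran-3-ol (cis) | C=C(B1OC(C)(C)C(C)(C)O1)[C@H]1Oc2cc(O[Si](C(C)C)(C(C)C)C(C)C)c(C3(C)OCCO3)cc2[C@H]1O | intermediate
13 | C3 triethylsilyl ether of 12 (2R,3R) | C=C(B1OC(C)(C)C(C)(C)O1)[C@H]1Oc2cc(O[Si](C(C)C)(C(C)C)C(C)C)c(C3(C)OCCO3)cc2[C@H]1O[Si](CC)(CC)CC | intermediate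
14 | lithium (chloromethyl)borate formed from 13 and LiCH2Cl (2R,3R) | [Li+].C=C([B-]1(CCl)OC(C)(C)C(C)(C)O1)[C@H]1Oc2cc(O[Si](C(C)C)(C(C)C)C(C)C)c(C3(C)OCCO3)cc2[C@H]1O[Si](CC)(CC)CC | intermediate
15 | allylboronate, C1'–CH2–Bpin (2R,3R) | C=C(CB1OC(C)(C)C(C)(C)O1)[C@H]1Oc2cc(O[Si](C(C)C)(C(C)C)C(C)C)c(C3(C)OCCO3)cc2[C@H]1O[Si](CC)(CC)CC | intermediate
16 | 2-[(2R,3R)-5-(2-methyl-1,3-dioxolan-2-yl)-3-(triethylsilyloxy)-6-(triisopropylsilyloxy)-2,3-dihydro-1-benzofuran-2-yl]prop-2-en-1-ol | C=C(CO)[C@H]1Oc2cc(O[Si](C(C)C)(C(C)C)C(C)C)c(C3(C)OCCO3)cc2[C@H]1O[Si](CC)(CC)CC | intermediate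
17 | acetate of 16 (2R,3R) | C=C(COC(C)=O)[C@H]1Oc2cc(O[Si](C(C)C)(C(C)C)C(C)C)c(C3(C)OCCO3)cc2[C@H]1O[Si](CC)(CC)CC | intermediate
18 | keto triethylsilyl ether, 17 with the dioxolane hydrolysed to C5 acetyl (2R,3R) | C=C(COC(C)=O)[C@H]1Oc2cc(O[Si](C(C)C)(C(C)C)C(C)C)c(C(C)=O)cc2[C@H]1O[Si](CC)(CC)CC | intermediate
19 | 2-[(2R,3R)-5-acetyl-3-hydroxy-6-(triisopropylsilyloxy)-2,3-dihydro-1-benzofuran-2-yl]prop-2-en-1-yl acetate | C=C(COC(C)=O)[C@H]1Oc2cc(O[Si](C(C)C)(C(C)C)C(C)C)c(C(C)=O)cc2[C@H]1O | intermediate
20 | angelic acid, (Z)-2-methylbut-2-enoic acid | C/C=C(/C)C(=O)O | starting material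
21 | angelic 2,4,6-trichlorobenzoic anhydride (Z) | C/C=C(/C)C(=O)OC(=O)c1c(Cl)cc(Cl)cc1Cl | intermediate
22 | (2R,3R)-5-acetyl-2-(3-acetoxyprop-1-en-2-yl)-6-(triisopropylsilyloxy)-2,3-dihydro-1-benzofuran-3-yl (Z)-2-methylbut-2-enoate | C=C(COC(C)=O)[C@H]1Oc2cc(O[Si](C(C)C)(C(C)C)C(C)C)c(C(C)=O)cc2[C@H]1OC(=O)/C(C)=C\C | intermediate
23 | (2R,3R)-5-acetyl-2-(3-acetoxyprop-1-en-2-yl)-6-hydroxy-2,3-dihydro-1-benzofuran-3-yl (Z)-2-methylbut-2-enoate | C=C(COC(C)=O)[C@H]1Oc2cc(O)c(C(C)=O)cc2[C@H]1OC(=O)/C(C)=C\C | target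

Total step count: 12. Longest linear sequence: 12 steps (1 to 23).

**Steps most likely to fail**

Step 6. The chiral copper complex may discriminate poorly between the two aldehyde faces. The allylcopper may also lose its Z geometry by σ–π–σ equilibration before ring closure, which would erode both enantiomeric purity and cis selectivity.

The fallback takes the absolute configuration from a resolution instead of from the catalyst. It sets out from 9 and 10.
- The two are cyclised with an achiral catalyst (CuCl, Xantphos, NaOtBu, THF) to the racemic cis O-pinacolboryl ether F1. Aqueous work-up then gives the racemic cis alcohol F2.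
- Esterification with (S)-O-methylmandelic acid (DCC, DMAP cat., CH2Cl2, 0 °C) should give the (2R,3R) O-methylmandelate F3 beside the (2S,3S) O-methylmandelate F4.
- The two esters are separated by chromatography, and their NMR anisotropy differences also allow the configuration to be assigned.
- Reductive cleavage of F3 with i-Bu2AlH (CH2Cl2, −78 °C) comes back to the route at 12.

Step 5. n-BuLi may deprotonate the allenyl α-C–H, or that proton may be transferred to the aryllithium. Either process would consume the aryl anion before DMF arrives.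

The fallback installs the formyl carbon before the allene exists and passes the base step at the alcohol oxidation level. It sets out from 5.
- Double lithiation (n-BuLi, 2.1 equiv, THF, −78 °C) gives the dilithio species F5.
- One equivalent of DMF at −78 °C should be taken up only by the aryl C–Li bond of F5, which gives the propargyloxy aldehyde F6 after quench.
- NaBH4 (MeOH/THF, 0 °C) reduces F6 to the propargyloxy benzylic alcohol F7.
- KOtBu (1.3 equiv, THF, 0 °C to rt) isomerises the potassium alkoxide of F7 to the allenyloxy benzylic alcohol F8.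
- MnO2 (CH2Cl2, rt) oxidises the electron-rich benzylic alcohol under neutral conditions and comes back to the route at 9.

Step 8. In borate 14 the tetracoordinate boron sits β to the aryloxy oxygen O1. Ring-opening elimination of the aryloxide, which would regenerate an allene, may therefore compete with the 1,2-shift.

The fallback brings in the extra carbon as CO and needs no long-lived borate. It sets out from 13.
- Oxidative methoxycarbonylation of the alkenylboronate (Pd(OAc)2, PPh3, p-benzoquinone, CO 1 atm, MeOH, rt) should give the methyl acrylate F9.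
- 1,2-Reduction of F9 with i-Bu2AlH (CH2Cl2, −78 °C) comes back to the route at 16.

**Further compounds**
F1 | step 6 | racemic cis O-pinacolboryl ether (both enantiomers of 11) | C=C(B1OC(C)(C)C(C)(C)O1)[C@H]1Oc2cc(O[Si](C(C)C)(C(C)C)C(C)C)c(C3(C)OCCO3)cc2[C@H]1OB1OC(C)(C)C(C)(C)O1.C=C(B1OC(C)(C)C(C)(C)O1)[C@@H]1Oc2cc(O[Si](C(C)C)(C(C)C)C(C)C)c(C3(C)OCCO3)cc2[C@@H]1OB1OC(C)(C)C(C)(C)O1
F2 | step 6 | racemic cis alcohol (both enantiomers of 12) | C=C(B1OC(C)(C)C(C)(C)O1)[C@H]1Oc2cc(O[Si](C(C)C)(C(C)C)C(C)C)c(C3(C)OCCO3)cc2[C@H]1O.C=C(B1OC(C)(C)C(C)(C)O1)[C@@H]1Oc2cc(O[Si](C(C)C)(C(C)C)C(C)C)c(C3(C)OCCO3)cc2[C@@H]1O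
F3 | step 6 | (S)-O-methylmandelate of the (2R,3R) alcohol 12 | C=C(B1OC(C)(C)C(C)(C)O1)[C@H]1Oc2cc(O[Si](C(C)C)(C(C)C)C(C)C)c(C3(C)OCCO3)cc2[C@H]1OC(=O)[C@@H](OC)c1ccccc1
F4 | step 6 | (S)-O-methylmandelate of the (2S,3S) alcohol | C=C(B1OC(C)(C)C(C)(C)O1)[C@@H]1Oc2cc(O[Si](C(C)C)(C(C)C)C(C)C)c(C3(C)OCCO3)cc2[C@@H]1OC(=O)[C@@H](OC)c1ccccc1
F5 | step 5 | dilithio species from 5 (aryl C–Li and acetylide C–Li) | [Li]C#CCOc1cc(O[Si](C(C)C)(C(C)C)C(C)C)c(C2(C)OCCO2)cc1[Li]
F6 | step 5 | 5-(2-methyl-1,3-dioxolan-2-yl)-2-(prop-2-yn-1-yloxy)-4-(triisopropylsilyloxy)benzaldehyde | C#CCOc1cc(O[Si](C(C)C)(C(C)C)C(C)C)c(C2(C)OCCO2)cc1C=O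
F7 | step 5 | [5-(2-methyl-1,3-dioxolan-2-yl)-2-(prop-2-yn-1-yloxy)-4-(triisopropylsilyloxy)phenyl]methanol | C#CCOc1cc(O[Si](C(C)C)(C(C)C)C(C)C)c(C2(C)OCCO2)cc1CO
F8 | step 5 | [5-(2-methyl-1,3-dioxolan-2-yl)-2-(propa-1,2-dien-1-yloxy)-4-(triisopropylsilyloxy)phenyl]methanol | C=C=COc1cc(O[Si](C(C)C)(C(C)C)C(C)C)c(C2(C)OCCO2)cc1CO
F9 | step 8 | methyl 2-[(2R,3R)-5-(2-methyl-1,3-dioxolan-2-yl)-3-(triethylsilyloxy)-6-(triisopropylsilyloxy)-2,3-dihydro-1-benzofuran-2-yl]prop-2-enoate | C=C(C(=O)OC)[C@H]1Oc2cc(O[Si](C(C)C)(C(C)C)C(C)C)c(C3(C)OCCO3)cc2[C@H]1O[Si](CC)(CC)CC
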